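Numbering used throughout: unit 1 is unprimed (O1, C2, C3, C4, C4a, C8a, ring A, anisyl group on C2); unit 2 is primed (ring A', 4-oxygenated phenyl on C2'). Compounds are numbered 1–24 in the order of the steps.

## Analysis of the target

The target is a 3,3'-linked biflavanone: two 2-arylchroman-4-one units joined through C3 and C3', unit 1 with a 4-methoxyphenyl group at C2 and unit 2 with a 4-hydroxyphenyl group at C2', both benzo rings being of the phloroglucinol type with free hydroxyls at C5, C7, C5' and C7'. The four stereocentres form one contiguous chain, C2 (S), C3 (R), C3' (S) and C2' (S), which places the aryl group and the C3–C3' bond trans in unit 1 but cis in unit 2, so that the halves are not related by symmetry and no dimerisation of one flavanone can lead to the compound. C3 and C3' each lie alpha to a ketone and beta to a ring aryloxy oxygen, so base can epimerise them or open ring C; the cis unit 2 is the less stable arrangement and has to be made under kinetic control and handled gently afterwards. One aryl methyl ether must persist beside five phenols, which calls for benzyl protection of the phenols and rules out ether-cleaving Lewis acids at the end. The hard parts are the crowded C3–C3' link between two methines, the unlike relative configuration of the two units, and two enolisable carbonyl groups in a 1,4-relation. The strategy rests on unit 1: O1 and C4 sit on adjacent carbons of ring A (C8a and C4a), and the trans C2–C3 pair has C2 benzylic to an electron-rich anisyl ring. This is the pattern left when an o-quinone methide (O1=C8a–C4a=C4) adds to an E anethole-type alkene (C2=C3), with C3' and C4' arriving as an acetate chain on that alkene.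

## Retrosynthetic reasoning

**24 ⇒ 23.** The five O–benzyl bonds are cut first. The phenols are uncovered last because a free hydroxyl next to either ketone eases base-induced opening of ring C, and because hydrogenolysis is neutral and leaves the cis C2'/C3' pair alone. The aryl methyl ether of unit 1 is not affected. The forward step must remove five benzyl groups without reducing a ketone or cleaving the benzylic C2–O1 and C2'–O1' bonds.

**23 ⇒ 22.** The C4 carbonyl is traced back to a C4 methyl ether. While C4 is sp3, base can neither enolise C3 nor expel O1, and the molecule holds only one carbonyl group (that of unit 2) for enolate chemistry. The forward step must oxidise one benzylic ether C–H bond on the most electron-rich ring and nothing else.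

**22 ⇒ 20.** Ring C of unit 2 is opened at the O1'–C8a' aryl ether bond, not at C2'–O1'. The C2' oxygen then belongs to a secondary alcohol whose configuration passes into the ring unchanged; closure at C2' would instead need substitution at a 4-alkoxybenzylic carbon that ionises easily. The price is a leaving group on the arene, fluorine at the future C8a', activated by the ortho ketone. Forward, alkoxide 21 must displace fluoride faster than it fragments by retro-aldol reaction.

**20 ⇒ 16 + 17.** The C2'–C3' bond is cut as an aldol bond. This is the one disconnection of unit 2 that sets C3' and C2' together and uses the only ketone present. The cis relation in the ring corresponds to a syn aldol, which a closed transition state delivers. The forward reaction, run through enolates 18 and 19, must also choose the right face of the enolate next to C3.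

**16 ⇒ 11 + 15; 11 ⇒ 10; 15 ⇒ 14 ⇒ 13 ⇒ 12.** The C4'–C4a' bond is cut as an acyl substitution: aryllithium 15 adds to Weinreb amide 11, which stops at the ketone and is made from ester 10. Arene 14 carries bromine and fluorine in the required places and goes back by bromination to 13 and by double fluoride displacement to 12.

**10 ⇒ 2 + 6 + 7.** The O1–C2 and C3–C4 bonds of unit 1 are cut together. This removes ring C and three stereocentres in one operation and leads to 2, 6 and 7, each one or two steps from commerce. Cutting here and not at C2–aryl or C4–C4a lets the trans relation come from the E geometry of 6 and leaves C4 as an ether, the oxidation level the later steps need. The forward reaction has to generate methide 9 from 2 and 7 through acetal 8 and make it add to 6 with control of absolute configuration.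

**2 ⇒ 1; 6 ⇒ 5 ⇒ 3 + 4.** Aldehyde 2 comes from 1 by etherification of the two hydroxyls that are not tied up in the hydrogen bond to the formyl group. Ester 6 comes from acid 5, itself the arylation product of 4 with 3; the aryl–vinyl bond is cut because that coupling fixes the E geometry.

## Alternatives that were turned down

**Alternative 1:** The C2–aryl and C3–C3' bonds of unit 1 are cut together. In the forward key step the monovalent rhodium catalyst [RhCl(binap)]2 adds the arylzinc reagent (4-methoxyphenyl)zinc chloride A3 to C2 of 5,7-bis(benzyloxy)-4H-chromen-4-one A2. The metal enolate formed in this way is then alkylated at C3, anti to the new aryl group, by 2-bromo-1-[2,4-bis(benzyloxy)-6-fluorophenyl]ethan-1-one A4, which gives the trans diketone A1.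
- For: enantioselective conjugate arylation of a chromone such as A2 is a better-established way to set C2 than the chosen key step, so on enantiocontrol this alternative is stronger. C4 is a ketone from the start, which saves the late oxidation, and the sequence to the stage of ketone 16 is about three steps shorter.
- Against: the enolate generated from A2 and A3 has O1 in the beta position and can open ring C before it is alkylated by the hindered bromide A4, whose acidic alpha hydrogens invite proton exchange. A1 is a 1,4-diketone, so the later aldol at C3' would need one ketone enolised selectively next to an epimerisable C3 that can expel O1.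
- Comparison: the chosen strategy offers instead a C3 that cannot enolise through every base step, and a trans relation written into an alkene geometry.

**Alternative 2:** Ring A of unit 1 is cut at C4a–C5 and C8–C8a. Forward, 1,1-dimethoxy-3-(trimethylsilyloxy)buta-1,3-diene A7 adds across the brominated double bond of the trans dihydropyranone A6, and two eliminations aromatise the adduct to the flavanone A5.
- For: the regiochemistry is fixed by the polarity of the diene A7, and the two ring A oxygens arrive differentiated (5-methoxy, 7-hydroxy), which is stronger than the chosen route wherever differentiation matters.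
- Against: the target needs both oxygens free while a methyl ether on the anisyl ring must survive, so the 5-methoxy group of A5 would later have to be cleaved selectively by a Lewis acid on a base- and acid-sensitive 3-substituted flavanone. A6 is a vinylogous ester and a poor partner for the electron-rich diene A7, so forcing conditions would endanger C3 and the C2–O1 bond. A6 itself needs its own enantioselective synthesis, trans alkylation and bromination.
- Comparison: the result is again a C4 ketone with the diketone problem of alternative 1, reached in more steps while building an aromatic ring that the chosen route buys.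

**Alternative 3:** The C4–C4a bond of unit 1 is cut. Forward, bromine–lithium exchange on the aryl ether of the paraconic lactone A9 turns C4a into a nucleophile that attacks the lactone carbonyl in a Parham-type cyclisation. This closes ring C and releases the C2' oxygen, giving the hydroxy ester A8.
- For: C3, C3' and C2' are fixed beforehand in the rigid five-membered ring of A9, where relative configuration is easier to control and to prove than in the acyclic aldol of the chosen route; on the C3/C3' relation this alternative is stronger.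
- Against: C2 must be installed as an aryl ether at an anisyl carbinol that ionises readily, so its configuration is hard to secure. The exchange must outrun attack on the tert-butyl ester and deprotonation alpha to the lactone carbonyl. A8 is formed as a beta-alkoxide of an ester beside a new, enolisable C4 ketone, and turning its ester into the ring A' ketone would need protection of C4.
- Comparison: the chosen strategy sets C2 and C3 in one catalytic step and keeps C4 masked until the end, at the cost of a less certain aldol.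

Key step: step 4

Assumption: the phosphoric acid is taken as the enantiomer that leads to (2S,3S,4S)-10, chosen by trial.

## Route

Step 1
Reactants: 1 2,4,6-trihydroxybenzaldehyde
Product: 2 2,4-bis(benzyloxy)-6-hydroxybenzaldehyde
Conditions: BnBr (2.05 equiv), K2CO3, DMF, 0 °C to rt
Reagents that add atoms: benzyl bromide, BrCc1ccccc1
Why: Williamson ether synthesis; the para hydroxyl and one ortho hydroxyl are alkylated, while the last ortho hydroxyl is held in a hydrogen bond to the formyl oxygen and is the least nucleophilic, so two equivalents should stop at the bis-ether.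

Step 2
Reactants: 3 4-iodoanisole; 4 but-3-enoic acid
Product: 5 (E)-4-(4-methoxyphenyl)but-3-enoic acid
Conditions: Pd(OAc)2 (2 mol%), Et3N, MeCN, 80 °C; aq. HCl work-up
Reagents that add atoms: none
Why: Heck reaction; the aryl group adds to the terminal alkene carbon and beta-hydride elimination on the benzylic side should give the aryl-conjugated E alkene, with the carboxylate left out of conjugation.

Step 3
Reactants: 5 (E)-4-(4-methoxyphenyl)but-3-enoic acid
Product: 6 methyl (E)-4-(4-methoxyphenyl)but-3-enoate
Conditions: MeI, KHCO3, DMF, rt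
Reagents that add atoms: iodomethane, CI
Why: O-alkylation of the carboxylate by SN2 reaction; the weak base avoids both acid-promoted addition to the anethole-type alkene and migration of the double bond toward the ester.

Step 4
Reactants: 2 2,4-bis(benzyloxy)-6-hydroxybenzaldehyde; 6 methyl (E)-4-(4-methoxyphenyl)but-3-enoate; 7 trimethyl orthoformate
Product: 10 methyl 2-[(2S,3S,4S)-5,7-bis(benzyloxy)-4-methoxy-2-(4-methoxyphenyl)chroman-3-yl]acetate, via dimethyl acetal 8 (not isolated), via o-quinone methide 9 (not isolated)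
Conditions: 7 (1.5 equiv), 3,3'-bis(2,4,6-triisopropylphenyl)-1,1'-binaphthyl-2,2'-diyl hydrogen phosphate (10 mol%; enantiomer chosen to give (2S,3S,4S)-10), 5 Å molecular sieves, CH2Cl2, −20 °C to 0 °C
Reagents that add atoms: none
Why: Proposed new method: the acid converts 2 and 7 into acetal 8, which loses methanol to the E methide 9, held by the chiral phosphate as a hydrogen-bonded ion pair; the alkene 6 then bonds through its chain-bearing carbon to the methide carbon (C3–C4) and the ring A oxygen closes on the anisyl-stabilised benzylic carbon (O1–C2) in one asynchronous, suprafacial inverse-demand hetero-Diels–Alder event. The closest known reaction types are the acid-promoted three-component chroman synthesis from salicylaldehydes, orthoformates and styrenes and the chiral phosphoric acid catalysed [4+2] cycloaddition of o-quinone methides with styrenes; their union on an alpha-methoxy methide has not been shown. Ring C closes by [4+2] cycloaddition of the four-atom O=C–C=C unit of 9 with the two alkene carbons of 6. The trans relation of C2 and C3 is copied from the E geometry of 6 because both bonds form on one face of the alkene, and if the addition became stepwise, closure of the benzylic cation to the diequatorial ring should give the same trans pair. At C4 the anisyl ring is expected to lie endo over the methide, which places the methoxy group cis to the aryl group and trans to the side chain; this centre is removed in step 11, so its ratio does not matter. The absolute configuration of C2 and C3 is set by the phosphate, whose 2,4,6-triisopropylphenyl walls should leave one face of the bound methide open. Regioselectivity follows from the polarity of both partners (methide carbon electrophilic, alkene carbon remote from the anisyl ring nucleophilic), and the step needs the acid to ionise acetal 8 but not the C4 ether of 10, which the extra oxygen stabilisation of the acetal-derived cation and the low temperature should secure.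

Step 5
Reactants: 10 methyl 2-[(2S,3S,4S)-5,7-bis(benzyloxy)-4-methoxy-2-(4-methoxyphenyl)chroman-3-yl]acetate
Product: 11 2-[(2S,3S,4S)-5,7-bis(benzyloxy)-4-methoxy-2-(4-methoxyphenyl)chroman-3-yl]-N-methoxy-N-methylacetamide
Conditions: MeNH(OMe)·HCl, i-PrMgCl, THF, −20 °C to 0 °C
Reagents that add atoms: N,O-dimethylhydroxylamine hydrochloride, CNOC.Cl
Why: Weinreb amide formation by aminolysis of the ester with the magnesium amide made in the flask; no stereocentre is alpha to the carbonyl, so none is at risk.

Step 6
Reactants: 12 1,3,5-trifluorobenzene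
Product: 13 1,3-bis(benzyloxy)-5-fluorobenzene
Conditions: BnOH (2.2 equiv), NaH, NMP, rt to 100 °C (sealed vessel)
Reagents that add atoms: benzyl alcohol, OCc1ccccc1
Why: Two successive nucleophilic aromatic substitutions of fluoride by benzyloxide; each alkoxy group deactivates the ring further, so the third fluorine should stay.

Step 7
Reactants: 13 1,3-bis(benzyloxy)-5-fluorobenzene
Product: 14 1,5-bis(benzyloxy)-2-bromo-3-fluorobenzene
Conditions: NBS (1.0 equiv), MeCN, 0 °C to rt
Reagents that add atoms: N-bromosuccinimide, O=C1CCC(=O)N1Br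
Why: Electrophilic aromatic bromination; attack para to one benzyloxy group and ortho to the other, next to the small fluorine, is preferred over the position flanked by both benzyloxy groups, as with other 5-substituted resorcinol diethers.

Step 8
Reactants: 14 1,5-bis(benzyloxy)-2-bromo-3-fluorobenzene; 11 2-[(2S,3S,4S)-5,7-bis(benzyloxy)-4-methoxy-2-(4-methoxyphenyl)chroman-3-yl]-N-methoxy-N-methylacetamide
Product: 16 1-[2,4-bis(benzyloxy)-6-fluorophenyl]-2-[(2S,3S,4S)-5,7-bis(benzyloxy)-4-methoxy-2-(4-methoxyphenyl)chroman-3-yl]ethan-1-one, via aryllithium 15 (not isolated)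
Conditions: 14, n-BuLi, THF, −78 °C; then 11, −78 °C; aq. NH4Cl
Reagents that add atoms: none
Why: Bromine–lithium exchange followed by Weinreb ketone synthesis; the chelated tetrahedral intermediate prevents a second addition, and below −70 °C the ortho-fluoro aryllithium should not lose LiF to an aryne.

Step 9
Reactants: 16 1-[2,4-bis(benzyloxy)-6-fluorophenyl]-2-[(2S,3S,4S)-5,7-bis(benzyloxy)-4-methoxy-2-(4-methoxyphenyl)chroman-3-yl]ethan-1-one; 17 4-(benzyloxy)benzaldehyde
Product: 20 (2S,3S)-1-[2,4-bis(benzyloxy)-6-fluorophenyl]-3-[4-(benzyloxy)phenyl]-2-[(2S,3S,4S)-5,7-bis(benzyloxy)-4-methoxy-2-(4-methoxyphenyl)chroman-3-yl]-3-hydroxypropan-1-one, via lithium enolate 18 (not isolated), via titanium enolate 19 (not isolated)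
Conditions: LiN(SiMe3)2, THF, −78 °C; ClTi(OiPr)3, −78 °C to −40 °C; 17, −78 °C; aq. NH4Cl
Reagents that add atoms: none
Why: Aldol addition of a titanium triisopropoxide enolate through a Zimmerman–Traxler chair, which is syn-selective and is reinforced by the Z geometry expected for an aryl ketone with a branched substituent; the syn adduct maps onto the cis relation of C2' and C3'. The face of the enolate is chosen by A(1,3) strain: with H3 eclipsing the enolate double bond, the aldehyde should approach past the smaller C4 methoxy flank and away from the C2 anisyl group, which gives the required C3' configuration. The weakly Lewis acidic titanium reagent should leave the C4 ether intact.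

Step 10
Reactants: 20 (2S,3S)-1-[2,4-bis(benzyloxy)-6-fluorophenyl]-3-[4-(benzyloxy)phenyl]-2-[(2S,3S,4S)-5,7-bis(benzyloxy)-4-methoxy-2-(4-methoxyphenyl)chroman-3-yl]-3-hydroxypropan-1-one
Product: 22 (2S,3S)-5,7-bis(benzyloxy)-2-[4-(benzyloxy)phenyl]-3-[(2S,3S,4S)-5,7-bis(benzyloxy)-4-methoxy-2-(4-methoxyphenyl)chroman-3-yl]chroman-4-one, via sodium alkoxide 21 (not isolated)
Conditions: NaN(SiMe3)2 (1.05 equiv), THF/DMF, −40 °C to 0 °C; pH 7 buffer
Reagents that add atoms: none
Why: Intramolecular nucleophilic aromatic substitution (addition–elimination) of fluoride ortho to the ketone closes the six-membered ring; the C2'–O bond is not broken, so C2' keeps its configuration and the syn aldol becomes the 2',3'-cis chromanone. One equivalent of base at low temperature is meant to limit retro-aldol reaction and enolisation at C3'.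

Step 11
Reactants: 22 (2S,3S)-5,7-bis(benzyloxy)-2-[4-(benzyloxy)phenyl]-3-[(2S,3S,4S)-5,7-bis(benzyloxy)-4-methoxy-2-(4-methoxyphenyl)chroman-3-yl]chroman-4-one
Product: 23 (2S,3R)-5,7-bis(benzyloxy)-3-{(2S,3S)-5,7-bis(benzyloxy)-2-[4-(benzyloxy)phenyl]-4-oxochroman-3-yl}-2-(4-methoxyphenyl)chroman-4-one
Conditions: DDQ (1.2 equiv), CH2Cl2/pH 7 phosphate buffer, 0 °C
Reagents that add atoms: water, O
Why: Oxidation of an electron-rich benzylic methyl ether to the aryl ketone by DDQ, the reagent that functionalises C4 of 5,7-dialkoxyflavans by hydride abstraction; loss of hydride from C4–H gives a cation stabilised by the methoxy group and the three ring A oxygens, water adds, and the hemiketal loses methanol. Ring A of unit 1 is the most electron-rich site, and the direct route avoids a free C4 cation that could lose H3.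

Step 12
Reactants: 23 (2S,3R)-5,7-bis(benzyloxy)-3-{(2S,3S)-5,7-bis(benzyloxy)-2-[4-(benzyloxy)phenyl]-4-oxochroman-3-yl}-2-(4-methoxyphenyl)chroman-4-one
Product: 24 (2S,3R)-3-[(2S,3S)-5,7-dihydroxy-2-(4-hydroxyphenyl)-4-oxochroman-3-yl]-5,7-dihydroxy-2-(4-methoxyphenyl)chroman-4-one
Conditions: H2 (1 atm), Pd/C (10% palladium on carbon), EtOAc/MeOH, rt
Reagents that add atoms: none
Why: Catalytic hydrogenolysis of five aryl benzyl ethers under neutral conditions; the aryl methyl ether, the aryl ketones and the ring C–O bonds of flavanones normally survive, and no base is present to epimerise C3 or C3'.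

## Compound list

1 | 2,4,6-trihydroxybenzaldehyde | O=Cc1c(O)cc(O)cc1O | starting material
2 | 2,4-bis(benzyloxy)-6-hydroxybenzaldehyde | O=Cc1c(O)cc(OCc2ccccc2)cc1OCc1ccccc1 | intermediate
3 | 4-iodoanisole | COc1ccc(I)cc1 | starting material
4 | but-3-enoic acid | C=CCC(=O)O | starting material
5 | (E)-4-(4-methoxyphenyl)but-3-enoic acid | COc1ccc(/C=C/CC(=O)O)cc1 | intermediate
6 | methyl (E)-4-(4-methoxyphenyl)but-3-enoate | COC(=O)C/C=C/c1ccc(OC)cc1 | intermediate
7 | trimethyl orthoformate | COC(OC)OC | starting material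
8 | 3,5-bis(benzyloxy)-2-(dimethoxymethyl)phenol (not isolated) | COC(OC)c1c(O)cc(OCc2ccccc2)cc1OCc1ccccc1 | intermediate
9 | (6E)-3,5-bis(benzyloxy)-6-(methoxymethylidene)cyclohexa-2,4-dien-1-one (not isolated) | CO/C=C1/C(=O)C=C(OCc2ccccc2)C=C1OCc1ccccc1 | intermediate
10 | methyl 2-[(2S,3S,4S)-5,7-bis(benzyloxy)-4-methoxy-2-(4-methoxyphenyl)chroman-3-yl]acetate (2,3-trans, 3,4-trans) | COc1ccc([C@H]2Oc3cc(OCc4ccccc4)cc(OCc4ccccc4)c3[C@@H](OC)[C@@H]2CC(=O)OC)cc1 | intermediate
11 | 2-[(2S,3S,4S)-5,7-bis(benzyloxy)-4-methoxy-2-(4-methoxyphenyl)chroman-3-yl]-N-methoxy-N-methylacetamide | COc1ccc([C@H]2Oc3cc(OCc4ccccc4)cc(OCc4ccccc4)c3[C@@H](OC)[C@@H]2CC(=O)N(C)OC)cc1 | intermediate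
12 | 1,3,5-trifluorobenzene | Fc1cc(F)cc(F)c1 | starting material
13 | 1,3-bis(benzyloxy)-5-fluorobenzene | Fc1cc(OCc2ccccc2)cc(OCc2ccccc2)c1 | intermediate
14 | 1,5-bis(benzyloxy)-2-bromo-3-fluorobenzene | Fc1cc(OCc2ccccc2)cc(OCc2ccccc2)c1Br | intermediate
15 | [2,4-bis(benzyloxy)-6-fluorophenyl]lithium (not isolated) | [Li]c1c(F)cc(OCc2ccccc2)cc1OCc1ccccc1 | intermediate
16 | 1-[2,4-bis(benzyloxy)-6-fluorophenyl]-2-[(2S,3S,4S)-5,7-bis(benzyloxy)-4-methoxy-2-(4-methoxyphenyl)chroman-3-yl]ethan-1-one | COc1ccc([C@H]2Oc3cc(OCc4ccccc4)cc(OCc4ccccc4)c3[C@@H](OC)[C@@H]2CC(=O)c2c(F)cc(OCc3ccccc3)cc2OCc2ccccc2)cc1 | intermediate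
17 | 4-(benzyloxy)benzaldehyde | O=Cc1ccc(OCc2ccccc2)cc1 | starting material
18 | lithium (Z)-enolate of 16, lithium (Z)-1-[2,4-bis(benzyloxy)-6-fluorophenyl]-2-[(2S,3S,4S)-5,7-bis(benzyloxy)-4-methoxy-2-(4-methoxyphenyl)chroman-3-yl]ethen-1-olate (not isolated) | COc1ccc([C@H]2Oc3cc(OCc4ccccc4)cc(OCc4ccccc4)c3[C@@H](OC)[C@@H]2/C=C(\O[Li])c2c(F)cc(OCc3ccccc3)cc2OCc2ccccc2)cc1 | intermediate
19 | triisopropoxytitanium (Z)-enolate of 16 (not isolated) | COc1ccc([C@H]2Oc3cc(OCc4ccccc4)cc(OCc4ccccc4)c3[C@@H](OC)[C@@H]2/C=C(\O[Ti](OC(C)C)(OC(C)C)OC(C)C)c2c(F)cc(OCc3ccccc3)cc2OCc2ccccc2)cc1 | intermediate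
20 | (2S,3S)-1-[2,4-bis(benzyloxy)-6-fluorophenyl]-3-[4-(benzyloxy)phenyl]-2-[(2S,3S,4S)-5,7-bis(benzyloxy)-4-methoxy-2-(4-methoxyphenyl)chroman-3-yl]-3-hydroxypropan-1-one (syn aldol) | COc1ccc([C@H]2Oc3cc(OCc4ccccc4)cc(OCc4ccccc4)c3[C@@H](OC)[C@@H]2[C@@H]([C@H](O)c2ccc(OCc3ccccc3)cc2)C(=O)c2c(F)cc(OCc3ccccc3)cc2OCc2ccccc2)cc1 | intermediate
21 | sodium alkoxide of 20 (not isolated) | COc1ccc([C@H]2Oc3cc(OCc4ccccc4)cc(OCc4ccccc4)c3[C@@H](OC)[C@@H]2[C@@H]([C@H](O[Na])c2ccc(OCc3ccccc3)cc2)C(=O)c2c(F)cc(OCc3ccccc3)cc2OCc2ccccc2)cc1 | intermediate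
22 | (2S,3S)-5,7-bis(benzyloxy)-2-[4-(benzyloxy)phenyl]-3-[(2S,3S,4S)-5,7-bis(benzyloxy)-4-methoxy-2-(4-methoxyphenyl)chroman-3-yl]chroman-4-one (chromanone unit 2,3-cis) | COc1ccc([C@H]2Oc3cc(OCc4ccccc4)cc(OCc4ccccc4)c3[C@@H](OC)[C@@H]2[C@@H]2C(=O)c3c(OCc4ccccc4)cc(OCc4ccccc4)cc3O[C@@H]2c2ccc(OCc3ccccc3)cc2)cc1 | intermediate
23 | (2S,3R)-5,7-bis(benzyloxy)-3-{(2S,3S)-5,7-bis(benzyloxy)-2-[4-(benzyloxy)phenyl]-4-oxochroman-3-yl}-2-(4-methoxyphenyl)chroman-4-one (unit 1 trans, unit 2 cis) | COc1ccc([C@H]2Oc3cc(OCc4ccccc4)cc(OCc4ccccc4)c3C(=O)[C@@H]2[C@@H]2C(=O)c3c(OCc4ccccc4)cc(OCc4ccccc4)cc3O[C@@H]2c2ccc(OCc3ccccc3)cc2)cc1 | intermediate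
24 | (2S,3R)-3-[(2S,3S)-5,7-dihydroxy-2-(4-hydroxyphenyl)-4-oxochroman-3-yl]-5,7-dihydroxy-2-(4-methoxyphenyl)chroman-4-one (unit 1 trans, unit 2 cis) | COc1ccc([C@H]2Oc3cc(O)cc(O)c3C(=O)[C@@H]2[C@@H]2C(=O)c3c(O)cc(O)cc3O[C@@H]2c2ccc(O)cc2)cc1 | target

## Step count and risk

Total: 12 steps. Longest linear sequence: 9 steps (steps 2, 3, 4, 5, 8, 9, 10, 11, 12).

**Step 4 (key step, proposed new method).** The most likely failure is poor enantiofacial discrimination: alkene 6 has no hydrogen-bond donor to anchor it to the phosphate, so the ion pair alone must shield one face of 9. A second danger is slow ionisation of the C4 ether of 10, leading to loss of H3. Fallback, from 2, 6 and 7, returning at 10: the three-component reaction is run in its known racemic form with an achiral acid (diphenyl hydrogen phosphate, or catalytic CF3SO3H if more acidity is needed) to give racemic methyl 2-[(2S*,3S*,4S*)-5,7-bis(benzyloxy)-4-methoxy-2-(4-methoxyphenyl)chroman-3-yl]acetate F1. The enantiomers are then separated by preparative chromatography on a chiral stationary phase, which delivers 10 at the cost of half the material.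

**Step 9.** The most likely failure is poor facial selectivity at the enolate carbon. The two flanks of C3 (C2 with its anisyl group, C4 with its methoxy group and the fused ring) are both oxygenated benzylic carbons of similar size, so substrate control of C3' may be weak; incomplete syn selectivity would add further isomers. Fallback, from 10, returning at 20, with the two new centres set by an Evans auxiliary instead of by the substrate: saponification (LiOH, THF/H2O) gives 2-[(2S,3S,4S)-5,7-bis(benzyloxy)-4-methoxy-2-(4-methoxyphenyl)chroman-3-yl]acetic acid F2. Pivaloyl chloride and Et3N (THF, −20 °C) convert it into the mixed anhydride 2-[(2S,3S,4S)-5,7-bis(benzyloxy)-4-methoxy-2-(4-methoxyphenyl)chroman-3-yl]acetic pivalic anhydride F3, which is used without isolation to acylate lithiated (S)-4-benzyl-oxazolidin-2-one and gives the imide (S)-4-benzyl-3-{2-[(2S,3S,4S)-5,7-bis(benzyloxy)-4-methoxy-2-(4-methoxyphenyl)chroman-3-yl]acetyl}oxazolidin-2-one F4. The Evans syn aldol with 17 (n-Bu2BOTf, i-Pr2NEt, CH2Cl2, −78 °C, excess amine to protect the C4 ether) gives the (2S,3S) adduct (S)-4-benzyl-3-{(2S,3S)-3-[4-(benzyloxy)phenyl]-2-[(2S,3S,4S)-5,7-bis(benzyloxy)-4-methoxy-2-(4-methoxyphenyl)chroman-3-yl]-3-hydroxypropanoyl}oxazolidin-2-one F5. Transamination (MeNH(OMe)·HCl, AlMe3, CH2Cl2, −20 °C to 0 °C) gives the hydroxy Weinreb amide (2S,3S)-3-[4-(benzyloxy)phenyl]-2-[(2S,3S,4S)-5,7-bis(benzyloxy)-4-methoxy-2-(4-methoxyphenyl)chroman-3-yl]-3-hydroxy-N-methoxy-N-methylpropanamide F6, and excess aryllithium 15 at −78 °C converts F6 into 20.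

**Step 10.** The most likely failure is retro-aldol fragmentation and re-addition of alkoxide 21, which scrambles C2' and C3', or base-mediated epimerisation of the cis chromanone at C3' once formed. Both compete because the ketone, flanked by two ortho substituents, is twisted out of the ring plane and activates the fluoride only weakly. Fallback, from 20, returning at 22, with the carbonyl removed before base is used: chelation-controlled reduction (Et2BOMe, NaBH4, THF/MeOH, −78 °C) gives the syn diol (1R,2S,3S)-1-[2,4-bis(benzyloxy)-6-fluorophenyl]-3-[4-(benzyloxy)phenyl]-2-[(2S,3S,4S)-5,7-bis(benzyloxy)-4-methoxy-2-(4-methoxyphenyl)chroman-3-yl]propane-1,3-diol F7, which can neither fragment nor enolise. Ring closure by fluoride displacement on the arene (NaH, DMF, 60–90 °C; only the C2' alkoxide can reach the fluorinated carbon through a six-membered ring) gives (2S,3R,4R)-5,7-bis(benzyloxy)-2-[4-(benzyloxy)phenyl]-3-[(2S,3S,4S)-5,7-bis(benzyloxy)-4-methoxy-2-(4-methoxyphenyl)chroman-3-yl]chroman-4-ol F8, and Dess–Martin oxidation of F8 gives 22.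

**Step 11.** The most likely failure is loss of site selectivity in the hydride abstraction, since C2–H and C2'–H are also benzylic ether positions next to 4-alkoxyphenyl rings, or deprotonation of the cationic intermediate at C3. Fallback, from 22, returning at 23: hydrolytic exchange of the C4 ether (pyridinium p-toluenesulfonate, acetone/H2O, 40 °C, stopped early to limit elimination toward C3) gives the alcohol (2S,3S)-5,7-bis(benzyloxy)-2-[4-(benzyloxy)phenyl]-3-[(2S,3S,4S)-5,7-bis(benzyloxy)-4-hydroxy-2-(4-methoxyphenyl)chroman-3-yl]chroman-4-one F9, whose C4 epimer would serve equally, and Dess–Martin periodinane oxidises F9 to 23.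

**Step 8.** The most likely failure is elimination of LiF from 15 to an aryne if addition to the amide is slow at −78 °C and the mixture has to be warmed. Fallback, from 10, returning at 16: reduction with i-Bu2AlH (CH2Cl2, −78 °C) gives 2-[(2S,3S,4S)-5,7-bis(benzyloxy)-4-methoxy-2-(4-methoxyphenyl)chroman-3-yl]acetaldehyde F10, which reacts with 15 rapidly at −78 °C to give the carbinol 1-[2,4-bis(benzyloxy)-6-fluorophenyl]-2-[(2S,3S,4S)-5,7-bis(benzyloxy)-4-methoxy-2-(4-methoxyphenyl)chroman-3-yl]ethan-1-ol F11 as both epimers at the carbinol carbon. Dess–Martin oxidation of F11 then gives 16.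

## Further compounds

F1 | step 4 | racemic methyl 2-[(2S*,3S*,4S*)-5,7-bis(benzyloxy)-4-methoxy-2-(4-methoxyphenyl)chroman-3-yl]acetate | COc1ccc([C@H]2Oc3cc(OCc4ccccc4)cc(OCc4ccccc4)c3[C@@H](OC)[C@@H]2CC(=O)OC)cc1.COc1ccc([C@@H]2Oc3cc(OCc4ccccc4)cc(OCc4ccccc4)c3[C@H](OC)[C@H]2CC(=O)OC)cc1
F2 | step 9 | 2-[(2S,3S,4S)-5,7-bis(benzyloxy)-4-methoxy-2-(4-methoxyphenyl)chroman-3-yl]acetic acid | COc1ccc([C@H]2Oc3cc(OCc4ccccc4)cc(OCc4ccccc4)c3[C@@H](OC)[C@@H]2CC(=O)O)cc1
F3 | step 9 | 2-[(2S,3S,4S)-5,7-bis(benzyloxy)-4-methoxy-2-(4-methoxyphenyl)chroman-3-yl]acetic pivalic anhydride (not isolated) | COc1ccc([C@H]2Oc3cc(OCc4ccccc4)cc(OCc4ccccc4)c3[C@@H](OC)[C@@H]2CC(=O)OC(=O)C(C)(C)C)cc1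
F4 | step 9 | (S)-4-benzyl-3-{2-[(2S,3S,4S)-5,7-bis(benzyloxy)-4-methoxy-2-(4-methoxyphenyl)chroman-3-yl]acetyl}oxazolidin-2-one | COc1ccc([C@H]2Oc3cc(OCc4ccccc4)cc(OCc4ccccc4)c3[C@@H](OC)[C@@H]2CC(=O)N2C(=O)OC[C@@H]2Cc2ccccc2)cc1
F5 | step 9 | (S)-4-benzyl-3-{(2S,3S)-3-[4-(benzyloxy)phenyl]-2-[(2S,3S,4S)-5,7-bis(benzyloxy)-4-methoxy-2-(4-methoxyphenyl)chroman-3-yl]-3-hydroxypropanoyl}oxazolidin-2-one | COc1ccc([C@H]2Oc3cc(OCc4ccccc4)cc(OCc4ccccc4)c3[C@@H](OC)[C@@H]2[C@@H]([C@H](O)c2ccc(OCc3ccccc3)cc2)C(=O)N2C(=O)OC[C@@H]2Cc2ccccc2)cc1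
F6 | step 9 | (2S,3S)-3-[4-(benzyloxy)phenyl]-2-[(2S,3S,4S)-5,7-bis(benzyloxy)-4-methoxy-2-(4-methoxyphenyl)chroman-3-yl]-3-hydroxy-N-methoxy-N-methylpropanamide | COc1ccc([C@H]2Oc3cc(OCc4ccccc4)cc(OCc4ccccc4)c3[C@@H](OC)[C@@H]2[C@@H]([C@H](O)c2ccc(OCc3ccccc3)cc2)C(=O)N(C)OC)cc1
F7 | step 10 | (1R,2S,3S)-1-[2,4-bis(benzyloxy)-6-fluorophenyl]-3-[4-(benzyloxy)phenyl]-2-[(2S,3S,4S)-5,7-bis(benzyloxy)-4-methoxy-2-(4-methoxyphenyl)chroman-3-yl]propane-1,3-diol | COc1ccc([C@H]2Oc3cc(OCc4ccccc4)cc(OCc4ccccc4)c3[C@@H](OC)[C@@H]2[C@@H]([C@H](O)c2ccc(OCc3ccccc3)cc2)[C@@H](O)c2c(F)cc(OCc3ccccc3)cc2OCc2ccccc2)cc1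
F8 | step 10 | (2S,3R,4R)-5,7-bis(benzyloxy)-2-[4-(benzyloxy)phenyl]-3-[(2S,3S,4S)-5,7-bis(benzyloxy)-4-methoxy-2-(4-methoxyphenyl)chroman-3-yl]chroman-4-ol | COc1ccc([C@H]2Oc3cc(OCc4ccccc4)cc(OCc4ccccc4)c3[C@@H](OC)[C@@H]2[C@@H]2[C@@H](O)c3c(OCc4ccccc4)cc(OCc4ccccc4)cc3O[C@@H]2c2ccc(OCc3ccccc3)cc2)cc1
F9 | step 11 | (2S,3S)-5,7-bis(benzyloxy)-2-[4-(benzyloxy)phenyl]-3-[(2S,3S,4S)-5,7-bis(benzyloxy)-4-hydroxy-2-(4-methoxyphenyl)chroman-3-yl]chroman-4-one | COc1ccc([C@H]2Oc3cc(OCc4ccccc4)cc(OCc4ccccc4)c3[C@@H](O)[C@@H]2[C@@H]2C(=O)c3c(OCc4ccccc4)cc(OCc4ccccc4)cc3O[C@@H]2c2ccc(OCc3ccccc3)cc2)cc1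
F10 | step 8 | 2-[(2S,3S,4S)-5,7-bis(benzyloxy)-4-methoxy-2-(4-methoxyphenyl)chroman-3-yl]acetaldehyde | COc1ccc([C@H]2Oc3cc(OCc4ccccc4)cc(OCc4ccccc4)c3[C@@H](OC)[C@@H]2CC=O)cc1
F11 | step 8 | 1-[2,4-bis(benzyloxy)-6-fluorophenyl]-2-[(2S,3S,4S)-5,7-bis(benzyloxy)-4-methoxy-2-(4-methoxyphenyl)chroman-3-yl]ethan-1-ol (both epimers at C1) | COc1ccc([C@H]2Oc3cc(OCc4ccccc4)cc(OCc4ccccc4)c3[C@@H](OC)[C@@H]2CC(O)c2c(F)cc(OCc3ccccc3)cc2OCc2ccccc2)cc1
A1 | alternative 1 | (2S,3R)-5,7-bis(benzyloxy)-3-{2-[2,4-bis(benzyloxy)-6-fluorophenyl]-2-oxoethyl}-2-(4-methoxyphenyl)chroman-4-one | COc1ccc([C@H]2Oc3cc(OCc4ccccc4)cc(OCc4ccccc4)c3C(=O)[C@@H]2CC(=O)c2c(F)cc(OCc3ccccc3)cc2OCc2ccccc2)cc1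
A2 | alternative 1 | 5,7-bis(benzyloxy)-4H-chromen-4-one | O=c1ccoc2cc(OCc3ccccc3)cc(OCc3ccccc3)c12
A3 | alternative 1 | (4-methoxyphenyl)zinc chloride | COc1ccc([Zn]Cl)cc1
A4 | alternative 1 | 2-bromo-1-[2,4-bis(benzyloxy)-6-fluorophenyl]ethan-1-one | O=C(CBr)c1c(F)cc(OCc2ccccc2)cc1OCc1ccccc1
A5 | alternative 2 | methyl 2-[(2S,3R)-7-hydroxy-5-methoxy-2-(4-methoxyphenyl)-4-oxochroman-3-yl]acetate | COc1ccc([C@H]2Oc3cc(O)cc(OC)c3C(=O)[C@@H]2CC(=O)OC)cc1
A6 | alternative 2 | methyl 2-[(2S,3R)-5-bromo-2-(4-methoxyphenyl)-4-oxo-3,4-dihydro-2H-pyran-3-yl]acetate | COc1ccc([C@H]2OC=C(Br)C(=O)[C@@H]2CC(=O)OC)cc1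
A7 | alternative 2 | 1,1-dimethoxy-3-(trimethylsilyloxy)buta-1,3-diene | COC(OC)=CC(=C)O[Si](C)(C)C
A8 | alternative 3 | tert-butyl (2S,3S)-3-[4-(benzyloxy)phenyl]-2-[(2S,3R)-5,7-bis(benzyloxy)-2-(4-methoxyphenyl)-4-oxochroman-3-yl]-3-hydroxypropanoate | COc1ccc([C@H]2Oc3cc(OCc4ccccc4)cc(OCc4ccccc4)c3C(=O)[C@@H]2[C@H](C(=O)OC(C)(C)C)[C@H](O)c2ccc(OCc3ccccc3)cc2)cc1
A9 | alternative 3 | tert-butyl (2S,3S,4R)-2-[4-(benzyloxy)phenyl]-4-{(S)-[3,5-bis(benzyloxy)-2-bromophenoxy](4-methoxyphenyl)methyl}-5-oxotetrahydrofuran-3-carboxylate | COc1ccc([C@@H](Oc2cc(OCc3ccccc3)cc(OCc3ccccc3)c2Br)[C@@H]2C(=O)O[C@H](c3ccc(OCc4ccccc4)cc3)[C@H]2C(=O)OC(C)(C)C)cc1
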